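Target read as 8α,15-dihydroxy-14-oxolabd-13(16)-en-19-oic acid (trans-decalin, axial 4β-CO2H, 5α-H, 9α-H, 10β-CH3). Labdane numbering is used throughout, also for open-chain compounds.
Retrosynthetic cuts, in order: C15–O and C13=C16 (side-chain end); C8–O and C8=C17; C4–C18 and C4–C19; then C6–C7 together with C5–C10 (both rings opened at once); then C4–C5, C1–C10 and C9–C11.
Enabling feature: ring B (C5–C6–C7–C8–C9–C10) has its only heteroatom at C8 and an unsubstituted C6H2–C7H2 edge, and C5 adjoins C4, which can be carried as a ketone. Ring B is therefore the retron of a 2-silyloxydiene (C7=C8(OSi)–C9=C10) plus vinyl ketone (C4(=O)–C5=C6) Diels–Alder reaction, with the C1–C3 chain of ring A as tether.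
Forward: acetylacetone supplies C7–C10 and C20. Alkylation (C11–C15), Z-enol triflate formation, B-alkyl Suzuki coupling (C1–C4) and vinyl addition (C5, C6) give an achiral open-chain trienone. One intramolecular Diels–Alder reaction closes rings A and B, and C19, C18, C17, C16 and the C15 oxygen then follow one at a time.
Stereochemistry: C10 comes from a chiral Brønsted acid in the cycloaddition. The rest is relayed from the axial C10 methyl group: C5 by equilibration next to the C4 ketone, C4 by α-face methylation, C9 by protonation next to the C8 ketone, and C8 by α-face O2 capture.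

Key step: step 7

Assumption: the sense of induction of the catalyst in step 7 cannot be derived with certainty for this intramolecular case. Both enantiomers are equally available, and the catalyst is used as the one found to deliver the drawn configuration.

Step 1
Reactants: 1 pentane-2,4-dione; 2 2-(3-chloropropyl)-2-methyl-1,3-dioxolane
Product: 4 3-[3-(2-methyl-1,3-dioxolan-2-yl)propyl]pentane-2,4-dione, via iodide 3 (not isolated)
Conditions: NaI (1.2 equiv), K2CO3 (1.5 equiv), DMF, 70 °C
Reagents that add atoms: none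
Why: Finkelstein exchange followed by C-alkylation of the soft β-diketone enolate with a primary iodide joins C9 to C11; the diketone is symmetrical, so no regiochemical question arises and no stereocentre is formed.

Step 2
Reactants: 4 3-[3-(2-methyl-1,3-dioxolan-2-yl)propyl]pentane-2,4-dione
Product: 5 (2Z)-3-acetyl-6-(2-methyl-1,3-dioxolan-2-yl)hex-2-en-2-yl trifluoromethanesulfonate (OTf cis to the acetyl group)
Conditions: LiOTf, Et3N, Tf2O, CH2Cl2, −20 → 0 °C
Reagents that add atoms: triflic anhydride, O=S(=O)(OS(=O)(=O)C(F)(F)F)C(F)(F)F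
Why: O-sulfonylation of the lithium-chelated, U-shaped β-diketone enolate (enol triflate formation) places the triflate cis to the remaining acetyl group, which fixes the C9=C10 geometry; both carbonyl groups are equivalent.

Step 3
Reactants: 6 but-3-enoic acid; 7 N,O-dimethylhydroxylamine hydrochloride
Product: 9 N-methoxy-N-methylbut-3-enamide, via acyl imidazolide 8 (not isolated)
Conditions: 1,1′-carbonyldiimidazole, CH2Cl2, 0 °C → rt; then 7
Reagents that add atoms: none
Why: Amide formation through the acyl imidazolide needs no added base, so the β,γ-double bond should not move into conjugation.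

Step 4
Reactants: 9 N-methoxy-N-methylbut-3-enamide; 5 (Z)-enol triflate
Product: 11 (5Z)-6-acetyl-N-methoxy-N,5-dimethyl-9-(2-methyl-1,3-dioxolan-2-yl)non-5-enamide, via B-alkyl-9-BBN 10 (not isolated)
Conditions: 9-BBN-H, THF, 0 °C → rt; then 5, PdCl2(dppf) (5 mol %), aq K3PO4, THF–DMF, rt → 40 °C
Reagents that add atoms: none
Why: Anti-Markovnikov hydroboration and B-alkyl Suzuki–Miyaura coupling with an activated β-acyl enol triflate form C1–C10 with retention of alkene geometry, so the tether ends up cis to the acetyl group.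

Step 5
Reactants: 11 (Z)-enone amide
Product: 13 (5Z)-N-methoxy-N,5-dimethyl-9-(2-methyl-1,3-dioxolan-2-yl)-6-[1-(triisopropylsilyloxy)vinyl]non-5-enamide, via lithium dienolate 12 (not isolated)
Conditions: LDA (1.05 equiv), THF, −78 °C; TIPSOTf
Reagents that add atoms: triisopropylsilyl triflate, CC(C)[Si](OS(=O)(=O)C(F)(F)F)(C(C)C)C(C)C
Why: Kinetic α′-deprotonation of the methyl ketone (most acidic and least hindered C–H) and O-silylation give the cross-conjugated 2-silyloxydiene; the less acidic amide is left alone.

Step 6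
Reactants: 13 silyl dienol ether amide
Product: 15 (7Z)-7-methyl-11-(2-methyl-1,3-dioxolan-2-yl)-8-[1-(triisopropylsilyloxy)vinyl]undeca-1,7-dien-3-one, via magnesium chelate 14 (not isolated)
Conditions: vinylmagnesium bromide, THF, −78 → −20 °C; cold pH 7 buffer; used promptly
Reagents that add atoms: vinylmagnesium bromide, C=C[Mg]Br
Why: Ketone synthesis from an N-methoxy-N-methylamide passes through a stable chelate that prevents over-addition, and the silyl dienol ether and ketal are inert to the Grignard reagent.

Step 7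
Reactants: 15 open-chain trienone
Product: 16 cis-decalone: 14,14-(ethylenedioxy)-8-(triisopropylsilyloxy)-16,17,18,19-tetranorlabd-8-en-4-one, 5β-H, 10β-CH3
Conditions: 3,3′-bis(2,4,6-triisopropylphenyl)-BINOL N-triflylphosphoramide (10 mol %, enantiomer chosen for the C10 configuration of 16), 4 Å MS, toluene (0.01 M), −60 → −20 °C
Reagents that add atoms: none
Why: The chiral acid binds the C4 carbonyl group and lowers the LUMO of the C5=C6 vinyl ketone, which then undergoes a concerted but asynchronous intramolecular [4+2] cycloaddition with the C7=C8(OTIPS)–C9=C10 diene, the C6–C7 bond (largest HOMO coefficient at C7, largest LUMO coefficient at C6) running ahead of C5–C10. The closest known reaction types are the intramolecular Diels–Alder reaction of 1,7,9-decatrien-3-ones and the N-triflylphosphoramide-catalysed enantioselective Diels–Alder reaction of alkyl vinyl ketones with 2-silyloxydienes. Ring B closes as the new cyclohexene of the cycloaddition (bonds C6–C7 and C5–C10), and ring A closes at the same time as the six-membered ring that the C1–C4 tether spans across C5–C10. C5 and C10 form suprafacially, and because the tether occupies the inside (Z) position at C10 only the transition state leading to the cis-fused decalone (5β-H, 10β-CH3) is geometrically open, so the relative configuration follows from the alkene geometry set in steps 2 and 4. The absolute configuration at quaternary C10 comes from the catalyst, whose 3,3′-aryl groups leave one face of the bound enone open. The step needs activation of the enone in preference to the ketal and the enol ether, which anhydrous low-temperature conditions and the bulky TIPS group should secure, and it delivers the Δ8(9) enol ether regiospecifically, which keeps C8 and C4 differentiated.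

Step 8
Reactants: 16 cis-decalone
Product: 17 trans-decalone: 14,14-(ethylenedioxy)-8-(triisopropylsilyloxy)-16,17,18,19-tetranorlabd-8-en-4-one, 5α-H, 10β-CH3
Conditions: NaOMe (0.2 equiv), MeOH–THF, rt; any remaining 16 is separated and resubmitted
Reagents that add atoms: none
Why: Base-mediated epimerisation through the C4 enolate can invert only C5, and the trans-fused ketone should be the more stable one, as in the 5β to 5α isomerisation of 4-oxo steroids; with C8 masked as its silyl enol ether no retro-Michael path is open.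

Step 9
Reactants: 17 trans-decalone
Product: 19 14,14-(ethylenedioxy)-8-(triisopropylsilyloxy)-16,17,18,19-tetranorlabda-3,8-dien-4-yl triflate (5α-H), via potassium enolate 18 (not isolated)
Conditions: KHMDS, THF, −78 °C; PhNTf2; aq NH4Cl
Reagents that add atoms: N-phenylbis(trifluoromethanesulfonimide), O=S(=O)(N(c1ccccc1)S(=O)(=O)C(F)(F)F)C(F)(F)F
Why: Kinetic deprotonation takes the unhindered C3 methylene and not the tertiary, neopentyl C5–H, and O-sulfonylation traps the enolate (enol triflate formation), so C5 is not touched.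

Step 10
Reactants: 19 Δ3-enol triflate
Product: 20 methyl 14,14-(ethylenedioxy)-8-(triisopropylsilyloxy)-16,17,18-trinorlabda-3,8-dien-19-oate (5α-H)
Conditions: Pd(OAc)2 (5 mol %), dppp, CO (1 atm), MeOH, Et3N, DMF, 40 °C
Reagents that add atoms: carbon monoxide, [C-]#[O+]; methanol, CO
Why: Palladium-catalysed alkoxycarbonylation of an enol triflate (oxidative addition, CO insertion, methanolysis) brings in C19 under weakly basic conditions that spare the enol ether and the ketal.

Step 11
Reactants: 20 Δ3-enoate
Product: 22 methyl 14,14-(ethylenedioxy)-8-(triisopropylsilyloxy)-16,17-dinorlabd-8-en-19-oate (4α-CH3, 4β-CO2CH3, 5α-H), via lithium ester enolate 21 (not isolated)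
Conditions: Li (2.2 equiv), NH3–THF, t-BuOH (1 equiv), −78 °C; then MeI
Reagents that add atoms: methyl iodide, CI
Why: Dissolving-metal reduction of the enoate gives the C4 ester enolate regiospecifically (reductive alkylation), and methyl iodide approaches from the α face, away from the axial C10 methyl group, which places C18 equatorial and the ester axial as in the podocarpic acid series.

Step 12
Reactants: 22 quaternary ester
Product: 23 methyl 14,14-(ethylenedioxy)-8-oxo-16,17-dinorlabdan-19-oate (9α-H, equatorial side chain)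
Conditions: TBAF, AcOH, THF, 0 °C → rt
Reagents that add atoms: none
Why: Fluoride cleaves the Si–O bond and the enolate is protonated at C9 from the open α face; this is also the thermodynamic result (equatorial 9β chain), so enolisation under the reaction conditions corrects any epimer.

Step 13
Reactants: 23 8-ketone
Product: 24 methyl 14,14-(ethylenedioxy)-16-norlabd-8(17)-en-19-oate
Conditions: Ph3PCH3Br, KOt-Bu, THF–toluene, 60 °C
Reagents that add atoms: methyltriphenylphosphonium bromide, C[P+](c1ccccc1)(c1ccccc1)c1ccccc1.[Br-]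
Why: Wittig methylenation is well known for 8-oxo ketones of the labdane type; C9 already holds its stable configuration and the hindered axial ester does not react.

Step 14
Reactants: 24 8(17)-alkene
Product: 25 methyl 14,14-(ethylenedioxy)-8α-hydroxy-16-norlabdan-19-oate
Conditions: Mn(dpm)3 (10 mol %), PhSiH3, O2 (1 atm), i-PrOH, 0 °C → rt
Reagents that add atoms: dioxygen, O=O
Why: In the Mukaiyama hydration, hydrogen-atom transfer to C17 gives the tertiary C8 radical, which should take up O2 from the α face because the 1,3-related axial C10 methyl group screens the β face, giving the equatorial 8α-alcohol and the axial C17 methyl group.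

Step 15
Reactants: 25 hydroxy ester
Product: 27 8α-hydroxy-14-oxo-16-norlabdan-19-oic acid, via acid ketal 26 (not isolated)
Conditions: NaSEt, DMF, 100 °C; then 1 M HCl, THF, rt
Reagents that add atoms: water, O
Why: SN2 dealkylation by thiolate attacks the O-methyl carbon and not the shielded axial carbonyl group, and the acidic work-up hydrolyses the dioxolane; the tertiary alcohol should tolerate both operations.

Step 16
Reactants: 27 keto acid
Product: 28 8α-hydroxy-14-oxolabd-13(16)-en-19-oic acid
Conditions: paraformaldehyde, i-Pr2NH·CF3CO2H, THF, reflux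
Reagents that add atoms: formaldehyde (as paraformaldehyde), C=O
Why: Acid-catalysed Mannich-type condensation and elimination (direct α-methylenation) runs through the more substituted enol, so C16 is placed on the C13 methylene and not on the C15 methyl group.

Step 17
Reactants: 28 enone acid
Product: 29 trimethylsilyl 8α,14-bis(trimethylsilyloxy)labda-13(16),14-dien-19-oate
Conditions: TMSOTf (4.5 equiv), Et3N, CH2Cl2, −10 °C; cold aq NaHCO3 wash, used crude
Reagents that add atoms: trimethylsilyl triflate, C[Si](C)(C)OS(=O)(=O)C(F)(F)F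
Why: In this soft enolisation C15 holds the only enolisable hydrogens of the enone, so the cross-conjugated 2-silyloxydiene forms, while the acid and the tertiary alcohol are masked in passing as TMS derivatives.

Step 18
Reactants: 29 tris-TMS dienol ether
Product: 31 8α,15-dihydroxy-14-oxolabd-13(16)-en-19-oic acid, via 15-silyloxy ketone 30 (not isolated)
Conditions: mCPBA (1.05 equiv), CH2Cl2–hexane, −20 °C; then citric acid, MeOH–H2O, rt
Reagents that add atoms: 3-chloroperbenzoic acid, O=C(OO)c1cccc(Cl)c1
Why: In the Rubottom oxidation the peracid epoxidises the electron-rich C14=C15 enol ether faster than the C13=C16 bond, silyl migration gives the 15-silyloxy ketone, and mild acid removes all three TMS groups without touching the enone or the tertiary alcohol.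

Compound list
1 | pentane-2,4-dione | CC(=O)CC(C)=O | starting material
2 | 2-(3-chloropropyl)-2-methyl-1,3-dioxolane | CC1(CCCCl)OCCO1 | starting material
3 | 2-(3-iodopropyl)-2-methyl-1,3-dioxolane | CC1(CCCI)OCCO1 | intermediate
4 | 3-[3-(2-methyl-1,3-dioxolan-2-yl)propyl]pentane-2,4-dione | CC(=O)C(CCCC1(C)OCCO1)C(C)=O | intermediate
5 | (2Z)-3-acetyl-6-(2-methyl-1,3-dioxolan-2-yl)hex-2-en-2-yl triflate | CC(=O)/C(CCCC1(C)OCCO1)=C(/C)OS(=O)(=O)C(F)(F)F | intermediate
6 | but-3-enoic acid | C=CCC(=O)O | starting material
7 | N,O-dimethylhydroxylamine hydrochloride | CNOC.Cl | starting material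
8 | 1-(but-3-enoyl)imidazole | C=CCC(=O)n1ccnc1 | intermediate
9 | N-methoxy-N-methylbut-3-enamide | C=CCC(=O)N(C)OC | intermediate
10 | 4-(9-borabicyclo[3.3.1]nonan-9-yl)-N-methoxy-N-methylbutanamide | CON(C)C(=O)CCCB1C2CCCC1CCC2 | intermediate
11 | (5Z)-6-acetyl-N-methoxy-N,5-dimethyl-9-(2-methyl-1,3-dioxolan-2-yl)non-5-enamide | CC(=O)/C(CCCC1(C)OCCO1)=C(/C)CCCC(=O)N(C)OC | intermediate
12 | lithium cross-conjugated dienolate of 11 | [Li+].C=C([O-])/C(CCCC1(C)OCCO1)=C(/C)CCCC(=O)N(C)OC | intermediate
13 | (5Z)-N-methoxy-N,5-dimethyl-9-(2-methyl-1,3-dioxolan-2-yl)-6-[1-(triisopropylsilyloxy)vinyl]non-5-enamide | C=C(O[Si](C(C)C)(C(C)C)C(C)C)/C(CCCC1(C)OCCO1)=C(/C)CCCC(=O)N(C)OC | intermediate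
14 | bromomagnesium hemiaminal chelate from 13 and vinylmagnesium bromide | C=CC(O[Mg]Br)(CCC/C(C)=C(/CCCC1(C)OCCO1)C(=C)O[Si](C(C)C)(C(C)C)C(C)C)N(C)OC | intermediate
15 | (7Z)-7-methyl-11-(2-methyl-1,3-dioxolan-2-yl)-8-[1-(triisopropylsilyloxy)vinyl]undeca-1,7-dien-3-one | C=CC(=O)CCC/C(C)=C(/CCCC1(C)OCCO1)C(=C)O[Si](C(C)C)(C(C)C)C(C)C | intermediate
16 | 14,14-(ethylenedioxy)-8-(triisopropylsilyloxy)-16,17,18,19-tetranorlabd-8-en-4-one, 5β-H (cis-fused) | CC1(CCCC2=C(O[Si](C(C)C)(C(C)C)C(C)C)CC[C@@H]3C(=O)CCC[C@]23C)OCCO1 | intermediate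
17 | 14,14-(ethylenedioxy)-8-(triisopropylsilyloxy)-16,17,18,19-tetranorlabd-8-en-4-one, 5α-H (trans-fused) | CC1(CCCC2=C(O[Si](C(C)C)(C(C)C)C(C)C)CC[C@H]3C(=O)CCC[C@]23C)OCCO1 | intermediate
18 | potassium Δ3-enolate of 17 | [K+].CC1(CCCC2=C(O[Si](C(C)C)(C(C)C)C(C)C)CC[C@H]3C([O-])=CCC[C@]23C)OCCO1 | intermediate
19 | 14,14-(ethylenedioxy)-8-(triisopropylsilyloxy)-16,17,18,19-tetranorlabda-3,8-dien-4-yl triflate | CC1(CCCC2=C(O[Si](C(C)C)(C(C)C)C(C)C)CC[C@H]3C(OS(=O)(=O)C(F)(F)F)=CCC[C@]23C)OCCO1 | intermediate
20 | methyl 14,14-(ethylenedioxy)-8-(triisopropylsilyloxy)-16,17,18-trinorlabda-3,8-dien-19-oate | CC1(CCCC2=C(O[Si](C(C)C)(C(C)C)C(C)C)CC[C@H]3C(C(=O)OC)=CCC[C@]23C)OCCO1 | intermediate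
21 | lithium C4 ester enolate from 20 | [Li+].CC1(CCCC2=C(O[Si](C(C)C)(C(C)C)C(C)C)CC[C@H]3C(=C([O-])OC)CCC[C@]23C)OCCO1 | intermediate
22 | methyl 14,14-(ethylenedioxy)-8-(triisopropylsilyloxy)-16,17-dinorlabd-8-en-19-oate | CC1(CCCC2=C(O[Si](C(C)C)(C(C)C)C(C)C)CC[C@H]3[C@@](C)(C(=O)OC)CCC[C@]23C)OCCO1 | intermediate
23 | methyl 14,14-(ethylenedioxy)-8-oxo-16,17-dinorlabdan-19-oate | CC1(CCC[C@@H]2[C@@]3(C)CCC[C@](C)(C(=O)OC)[C@@H]3CCC2=O)OCCO1 | intermediate
24 | methyl 14,14-(ethylenedioxy)-16-norlabd-8(17)-en-19-oate | CC1(CCC[C@@H]2[C@@]3(C)CCC[C@](C)(C(=O)OC)[C@@H]3CCC2=C)OCCO1 | intermediate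
25 | methyl 14,14-(ethylenedioxy)-8α-hydroxy-16-norlabdan-19-oate | CC1(CCC[C@@H]2[C@@]3(C)CCC[C@](C)(C(=O)OC)[C@@H]3CC[C@@]2(C)O)OCCO1 | intermediate
26 | 14,14-(ethylenedioxy)-8α-hydroxy-16-norlabdan-19-oic acid | CC1(CCC[C@@H]2[C@@]3(C)CCC[C@](C)(C(=O)O)[C@@H]3CC[C@@]2(C)O)OCCO1 | intermediate
27 | 8α-hydroxy-14-oxo-16-norlabdan-19-oic acid | CC(=O)CCC[C@@H]1[C@@]2(C)CCC[C@](C)(C(=O)O)[C@@H]2CC[C@@]1(C)O | intermediate
28 | 8α-hydroxy-14-oxolabd-13(16)-en-19-oic acid | C=C(CC[C@@H]1[C@@]2(C)CCC[C@](C)(C(=O)O)[C@@H]2CC[C@@]1(C)O)C(C)=O | intermediate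
29 | trimethylsilyl 8α,14-bis(trimethylsilyloxy)labda-13(16),14-dien-19-oate | C=C(CC[C@@H]1[C@@]2(C)CCC[C@](C)(C(=O)O[Si](C)(C)C)[C@@H]2CC[C@@]1(C)O[Si](C)(C)C)C(=C)O[Si](C)(C)C | intermediate
30 | trimethylsilyl 14-oxo-8α,15-bis(trimethylsilyloxy)labd-13(16)-en-19-oate | C=C(CC[C@@H]1[C@@]2(C)CCC[C@](C)(C(=O)O[Si](C)(C)C)[C@@H]2CC[C@@]1(C)O[Si](C)(C)C)C(=O)CO[Si](C)(C)C | intermediate
31 | 8α,15-dihydroxy-14-oxolabd-13(16)-en-19-oic acid | C=C(CC[C@@H]1[C@@]2(C)CCC[C@](C)(C(=O)O)[C@@H]2CC[C@@]1(C)O)C(=O)CO | target

Total step count: 18. Longest linear sequence: 17 (steps 1, 2 and 4–18; step 3 is a one-step side branch).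

Steps most likely to fail

Step 7. The tetrasubstituted Z-diene may be too slow to reach the reactive s-cis geometry at the low temperature that face selection needs. The acid may also protodesilylate the dienol ether, or the facial selectivity on the bound enone may be poor. The fallback moves stereocontrol from the catalyst to a covalently bound, removable auxiliary that also raises the reactivity of the dienophile. It sets out from 13. α-Lithiated (R)-p-tolyl vinyl sulfoxide (LDA, THF, −78 °C; both enantiomers are commercial) is acylated by 13 to give the 5-(p-tolylsulfinyl) trienone F1. The doubly activated dienophile of F1 should cyclise under control of the sulfinyl group (ZnBr2, CH2Cl2, −20 °C → rt) to the 5β-(p-tolylsulfinyl) cis-decalone F2. Reductive cleavage of the β-keto sulfoxide (Al/Hg, THF–H2O) followed by NaOMe equilibration returns to the route at 17.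

Step 16. The condensation may also occur at the C15 methyl group, a second methylene unit may be transferred, or the α-methylene ketone may oligomerise on heating. The fallback separates the regiochemical decision from the C–C bond formation. It sets out from 27. Thermodynamic silylation (Me3SiCl, NaI, Et3N, MeCN) gives the internal (Z)-silyl enol ether F3, in which acid and alcohol are also silylated. Dimethyl(methylene)ammonium iodide in CH2Cl2 and a mildly acidic work-up give the C13 Mannich base F4. One equivalent of mCPBA at 0 °C forms the amine N-oxide F5, whose Cope elimination at room temperature comes back to the route at 28.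

Step 14. The C8 radical may capture O2 with poor facial selectivity, or be reduced to the alkane by a second hydrogen-atom transfer.

Further compounds
F1 | step 7 | (7Z)-7-methyl-11-(2-methyl-1,3-dioxolan-2-yl)-2-(p-tolylsulfinyl)-8-[1-(triisopropylsilyloxy)vinyl]undeca-1,7-dien-3-one, sulfur configured as in (R)-p-tolyl vinyl sulfoxide | C=C(C(=O)CCC/C(C)=C(/CCCC1(C)OCCO1)C(=C)O[Si](C(C)C)(C(C)C)C(C)C)[S@@](=O)c1ccc(C)cc1
F2 | step 7 | 14,14-(ethylenedioxy)-5β-(p-tolylsulfinyl)-8-(triisopropylsilyloxy)-16,17,18,19-tetranorlabd-8-en-4-one (cis-fused) | CC1(CCCC2=C(O[Si](C(C)C)(C(C)C)C(C)C)CC[C@]3([S@@](=O)c4ccc(C)cc4)C(=O)CCC[C@]23C)OCCO1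
F3 | step 16 | trimethylsilyl (13Z)-8α,14-bis(trimethylsilyloxy)-16-norlabd-13-en-19-oate | C/C(O[Si](C)(C)C)=C/CC[C@@H]1[C@@]2(C)CCC[C@](C)(C(=O)O[Si](C)(C)C)[C@@H]2CC[C@@]1(C)O[Si](C)(C)C
F4 | step 16 | 16-(dimethylamino)-8α-hydroxy-14-oxolabdan-19-oic acid (both C13 epimers) | CC(=O)C(CN(C)C)CC[C@@H]1[C@@]2(C)CCC[C@](C)(C(=O)O)[C@@H]2CC[C@@]1(C)O
F5 | step 16 | N-oxide of F4 | CC(=O)C(C[N+](C)(C)[O-])CC[C@@H]1[C@@]2(C)CCC[C@](C)(C(=O)O)[C@@H]2CC[C@@]1(C)O
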